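The decalin is cut at two bonds of ring B, the C5–C10 ring fusion and C8–C9, which are the bonds an acyclic 1,7,9-decatriene forms in an intramolecular Diels–Alder reaction. The feature used is that C8, the methyl carbinol carbon of ring B, lies between the chain-bearing C9 and C7, so a 1-methyl-1-silyloxy diene (C5=C6–C7=C8) brings the tertiary oxygen with it. One cycloaddition closes rings A and B and sets C5, C8, C9 and C10 under control of the C3 silyl ether. Its precursor is a linear E β-methyl enoate (C9=C10) tied through C1–C4 to a Z silyl dienol ether; the farnesyl chain is added later at C11 by sulfone alkylation.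

Key step: step 11

Remark on numbering: carbons carry their drimane numbers throughout (ring carbons C1–C10, C11 on C9, C12 the methyl on C8). In the open-chain compounds, chain atoms 1–12 of the dodecatrienoate correspond to C11, C9, C10, C1, C2, C3, C4, C5, C6, C7, C8, C12. α/β refer to the drawing with the C10 methyl β.
Assumption: the oxazaborolidinone from N-tosyl-D-valine is taken to deliver the 3S aldol, by analogy with isobutyrate-derived ketene silyl acetals. The L-valine reagent would serve equally if the assay of the aldol showed the opposite sense.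
Assumption: 2-(2-bromoethyl)-2-methyl-1,3-dioxolane is taken as a purchasable building block.

Step 1
Reactants: 1 methyl geranate
Product: 3 methyl (2E)-3-methyl-6-oxohex-2-enoate, via secondary ozonide 2 (not isolated)
Conditions: O3 (1.0 equiv), CH2Cl2, −78 °C; then PPh3, −78 °C → rt
Reagents that add atoms: ozone, [O-][O+]=O
Why: Ozonolysis, in which ozone should add far faster to the electron-rich distal trisubstituted alkene than to the ester-conjugated one, and PPh3 reduces the ozonide to the aldehyde without creating a stereocentre.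

Step 2
Reactants: 4 S-ethyl 2-methylpropanethioate
Product: 6 {[1-(ethylsulfanyl)-2-methylprop-1-en-1-yl]oxy}trimethylsilane, via lithium thioester enolate 5 (not isolated)
Conditions: LiN(i-Pr)2, THF, −78 °C; then Me3SiCl, −78 °C → rt; distillation
Reagents that add atoms: chlorotrimethylsilane, C[Si](C)(C)Cl
Why: Enolization of the thioester and O-silylation give the ketene silyl thioacetal, which has no E/Z question because both alkene substituents are methyl.

Step 3
Reactants: 3 methyl (2E)-3-methyl-6-oxohex-2-enoate; 6 {[1-(ethylsulfanyl)-2-methylprop-1-en-1-yl]oxy}trimethylsilane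
Product: 7 S-ethyl (3S,6E)-3-hydroxy-8-methoxy-2,2,6-trimethyl-8-oxooct-6-enethioate
Conditions: N-tosyl-D-valine, BH3·THF, CH2Cl2, 0 °C → rt (promoter formation); then 3 and 6, −78 °C; pH 7 buffer
Reagents that add atoms: none
Why: Kiyooka-type asymmetric Mukaiyama aldol, in which the aldehyde bound to the valine-derived oxazaborolidinone is attacked on one face by the ketene silyl acetal to set the 3S carbinol (the later C3), while the thioester keeps the two acyl groups distinguishable.

Step 4
Reactants: 7 S-ethyl (3S,6E)-3-hydroxy-8-methoxy-2,2,6-trimethyl-8-oxooct-6-enethioate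
Product: 8 S-ethyl (3S,6E)-3-[(tert-butyldimethylsilyl)oxy]-8-methoxy-2,2,6-trimethyl-8-oxooct-6-enethioate
Conditions: TBSOTf, 2,6-lutidine, CH2Cl2, −78 → 0 °C
Reagents that add atoms: tert-butyldimethylsilyl triflate, CC(C)(C)[Si](C)(C)OS(=O)(=O)C(F)(F)F
Why: Silylation of a hindered secondary alcohol with a silyl triflate and a hindered base, which leaves the thioester, the enoate and the stereocentre untouched.

Step 5
Reactants: 8 S-ethyl (3S,6E)-3-[(tert-butyldimethylsilyl)oxy]-8-methoxy-2,2,6-trimethyl-8-oxooct-6-enethioate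
Product: 9 methyl (2E,6S)-6-[(tert-butyldimethylsilyl)oxy]-3,7,7-trimethyl-8-oxooct-2-enoate
Conditions: Et3SiH, 10% Pd/C, acetone, rt
Reagents that add atoms: none
Why: Fukuyama reduction, in which palladium inserts into the C–S bond and the silane delivers hydride, so only the thioester becomes an aldehyde while the methyl enoate stays; the quaternary α-carbon rules out epimerization and β-elimination.

Step 6
Reactants: 10 2-(2-bromoethyl)-2-methyl-1,3-dioxolane
Product: 11 5-{[2-(2-methyl-1,3-dioxolan-2-yl)ethyl]sulfanyl}-1-phenyl-1H-tetrazole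
Conditions: 1-phenyl-1H-tetrazole-5-thiol, K2CO3, DMF, rt
Reagents that add atoms: 1-phenyl-1H-tetrazole-5-thiol, Sc1nnnn1-c1ccccc1
Why: SN2 thioetherification of an unhindered primary bromide by the thiolate.

Step 7
Reactants: 11 5-{[2-(2-methyl-1,3-dioxolan-2-yl)ethyl]sulfanyl}-1-phenyl-1H-tetrazole
Product: 12 5-{[2-(2-methyl-1,3-dioxolan-2-yl)ethyl]sulfonyl}-1-phenyl-1H-tetrazole
Conditions: 30% H2O2, (NH4)6Mo7O24·4H2O (cat.), EtOH, 0 °C → rt
Reagents that add atoms: hydrogen peroxide, OO
Why: Molybdate-catalysed peroxide oxidation of a sulfide to the sulfone, the standard preparation of Julia–Kocienski reagents, which a dioxolane should tolerate.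

Step 8
Reactants: 12 5-{[2-(2-methyl-1,3-dioxolan-2-yl)ethyl]sulfonyl}-1-phenyl-1H-tetrazole; 9 methyl (2E,6S)-6-[(tert-butyldimethylsilyl)oxy]-3,7,7-trimethyl-8-oxooct-2-enoate
Product: 14 methyl (2E,6S,8E)-6-[(tert-butyldimethylsilyl)oxy]-3,7,7-trimethyl-10-(2-methyl-1,3-dioxolan-2-yl)deca-2,8-dienoate, via potassium sulfonyl carbanion 13 (not isolated)
Conditions: KN(SiMe3)2, DME, −78 °C; then 9, −78 °C → rt
Reagents that add atoms: none
Why: Julia–Kocienski olefination (addition to the non-enolizable aldehyde, Smiles rearrangement, loss of SO2 and tetrazololate), which should give the E alkene C5=C6 as is usual for phenyltetrazolyl sulfones with α-branched aldehydes; the ketal keeps the reagent from β-elimination.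

Step 9
Reactants: 14 methyl (2E,6S,8E)-6-[(tert-butyldimethylsilyl)oxy]-3,7,7-trimethyl-10-(2-methyl-1,3-dioxolan-2-yl)deca-2,8-dienoate
Product: 15 methyl (2E,6S,8E)-6-[(tert-butyldimethylsilyl)oxy]-3,7,7-trimethyl-11-oxododeca-2,8-dienoate
Conditions: PPTS (cat.), acetone–H2O, 40 °C
Reagents that add atoms: water, O
Why: Mild acid-catalysed ketal hydrolysis, which should release the β,γ-unsaturated methyl ketone because weak acid does not enolize it fast enough to move the alkene into conjugation, and which spares the secondary TBS ether.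

Step 10
Reactants: 15 methyl (2E,6S,8E)-6-[(tert-butyldimethylsilyl)oxy]-3,7,7-trimethyl-11-oxododeca-2,8-dienoate
Product: 16 methyl (2E,6S,8E,10Z)-6-[(tert-butyldimethylsilyl)oxy]-3,7,7-trimethyl-11-[(triethylsilyl)oxy]dodeca-2,8,10-trienoate
Conditions: Et3SiOTf, Et3N, CH2Cl2, −78 → 0 °C; filtration through Et3N-deactivated silica, used at once
Reagents that add atoms: triethylsilyl triflate, CC[Si](CC)(CC)OS(=O)(=O)C(F)(F)F
Why: Soft enolization (silyl triflate and amine), in which the doubly activated allylic C7 methylene should be deprotonated in preference to the C12 methyl to give the conjugated dienol ether, the Z isomer (oxygen cis to C6) being favoured because the E isomer would press the C12 methyl against C6–H by allylic strain.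

Step 11
Reactants: 16 methyl (2E,6S,8E,10Z)-6-[(tert-butyldimethylsilyl)oxy]-3,7,7-trimethyl-11-[(triethylsilyl)oxy]dodeca-2,8,10-trienoate
Product: 17 methyl 3β-[(tert-butyldimethylsilyl)oxy]-8α-[(triethylsilyl)oxy]drim-6-en-11-oate (5α-H, 9α-H, 10β-CH3; 3S,5R,8R,9R,10S)
Conditions: toluene (0.01 M), BHT (cat.), 2,6-di-tert-butyl-4-methylpyridine (cat.), sealed tube, 180 °C
Reagents that add atoms: none
Why: A thermal, concerted but asynchronous normal-demand [4+2] cycloaddition in which the electron-rich diene terminus C5 bonds to the enoate β-carbon C10 and the oxygen-bearing C8 to the α-carbon C9; the closest known reaction type is the type 1 intramolecular Diels–Alder reaction of undeca-2,8,10-trienoates and of 1-silyloxy dienes to trans-fused decalins. Ring B closes as the cyclohexene of the cycloaddition itself (bonds C5–C10 and C8–C9, C6=C7 left behind), and ring A closes as the fused cyclohexane completed by the four-atom tether C1–C4 across the new C5–C10 bond. C9 and C10 receive their cis ester/methyl relation suprafacially from the E enoate, C8 receives its α-oxygen and β-methyl relative to C5 from the Z enol ether (silyloxy inside, methyl outside), the trans relation of H5 and the C10 methyl comes from the ester-endo, tether-exo transition state, and the absolute sense of all four comes from the C3 silyl ether sitting equatorial on the chair-like tether. The step therefore needs endo selectivity, π-facial selectivity and faithful transfer of the enol ether geometry: the chair tether stiffened by the C4 gem-dimethyl group, the equatorial preference of the bulky OTBS group and the absence of any Lewis acid (a stepwise Michael/aldol path would uncouple C8 from the enol ether geometry) should secure them. The quaternary C4 and the outside position of the C8 methyl leave the diene no hydrogen for a [1,5] shift, and any E enol ether, which would have methyl inside, should cycloadd more slowly and stay behind.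

Step 12
Reactants: 17 methyl 3β-[(tert-butyldimethylsilyl)oxy]-8α-[(triethylsilyl)oxy]drim-6-en-11-oate
Product: 18 methyl 3β-[(tert-butyldimethylsilyl)oxy]-8α-[(triethylsilyl)oxy]driman-11-oate
Conditions: H2 (1 atm), PtO2 (cat.), EtOAc, rt
Reagents that add atoms: none
Why: Heterogeneous hydrogenation of the only alkene (C6=C7, cis-disubstituted), which creates no stereocentre and should leave the silyl ethers and the ester alone under neutral conditions.

Step 13
Reactants: 18 methyl 3β-[(tert-butyldimethylsilyl)oxy]-8α-[(triethylsilyl)oxy]driman-11-oate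
Product: 19 3β-[(tert-butyldimethylsilyl)oxy]-8α-[(triethylsilyl)oxy]driman-11-ol
Conditions: LiAlH4, THF, 0 °C → rt
Reagents that add atoms: none
Why: Hydride reduction of the ester to the primary C11 alcohol, with C9 secure because its substituent is already equatorial and both silyl ethers are stable to the reagent.

Step 14
Reactants: 19 3β-[(tert-butyldimethylsilyl)oxy]-8α-[(triethylsilyl)oxy]driman-11-ol
Product: 20 3β-[(tert-butyldimethylsilyl)oxy]-11-(phenylsulfanyl)-8α-[(triethylsilyl)oxy]drimane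
Conditions: PhSSPh, n-Bu3P, pyridine, 60 °C
Reagents that add atoms: diphenyl disulfide, c1ccc(SSc2ccccc2)cc1
Why: Hata reaction (Mitsunobu-type), in which the alcohol is activated as an alkoxyphosphonium ion and displaced by thiophenolate at the primary C11, a process established for β-branched primary alcohols of this terpenoid type.

Step 15
Reactants: 20 3β-[(tert-butyldimethylsilyl)oxy]-11-(phenylsulfanyl)-8α-[(triethylsilyl)oxy]drimane
Product: 21 3β-[(tert-butyldimethylsilyl)oxy]-11-(phenylsulfonyl)-8α-[(triethylsilyl)oxy]drimane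
Conditions: mCPBA, NaHCO3, CH2Cl2, 0 °C → rt
Reagents that add atoms: 3-chloroperoxybenzoic acid, OOC(=O)c1cccc(Cl)c1
Why: Buffered peracid oxidation of the sulfide to the sulfone, carried out while the molecule still contains no alkene.

Step 16
Reactants: 21 3β-[(tert-butyldimethylsilyl)oxy]-11-(phenylsulfonyl)-8α-[(triethylsilyl)oxy]drimane; 22 (2E,6E)-farnesyl bromide
Product: 24 3β-[(tert-butyldimethylsilyl)oxy]-11-[(2E,6E)-farnesyl]-11-(phenylsulfonyl)-8α-[(triethylsilyl)oxy]drimane (both C11 epimers), via lithiated sulfone 23 (not isolated)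
Conditions: n-BuLi, THF, −78 °C; then 22, DMPU, −78 → −20 °C
Reagents that add atoms: none
Why: SN2 alkylation of an α-sulfonyl carbanion with a reactive primary allylic bromide, which forms C11–C12 without touching the alkene geometries; the new C11 centre arises as a mixture that the next step removes.

Step 17
Reactants: 24 3β-[(tert-butyldimethylsilyl)oxy]-11-[(2E,6E)-farnesyl]-11-(phenylsulfonyl)-8α-[(triethylsilyl)oxy]drimane
Product: 25 3β-[(tert-butyldimethylsilyl)oxy]-11-[(2E,6E)-farnesyl]-8α-[(triethylsilyl)oxy]drimane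
Conditions: Na(Hg) (6% Na), Na2HPO4, MeOH–THF, −20 °C → rt
Reagents that add atoms: none
Why: Reductive desulfonylation by electron transfer cleaves the C11–S bond, and because the sulfone is homoallylic and not allylic no alkene can shift or isomerize.

Step 18
Reactants: 25 3β-[(tert-butyldimethylsilyl)oxy]-11-[(2E,6E)-farnesyl]-8α-[(triethylsilyl)oxy]drimane
Product: 26 11-[(2E,6E)-farnesyl]drimane-3β,8α-diol
Conditions: Bu4NF, THF, 60 °C
Reagents that add atoms: none
Why: Fluoride-induced cleavage of both silyl ethers under basic conditions, which avoid ionization of the tertiary C8 alcohol and protonation of the trisubstituted alkenes.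

Step 19
Reactants: 26 11-[(2E,6E)-farnesyl]drimane-3β,8α-diol
Product: 27 8α-hydroxy-11-[(2E,6E)-farnesyl]driman-3-one (the target)
Conditions: Dess–Martin periodinane, NaHCO3, CH2Cl2, rt
Reagents that add atoms: none
Why: Dess–Martin oxidation of the only secondary alcohol gives the C3 ketone; the tertiary C8 alcohol cannot be oxidized, and C4 is quaternary and C5 is not enolizable, so no stereocentre is at risk.

Compound list
1 | methyl geranate, methyl (2E)-3,7-dimethylocta-2,6-dienoate | COC(=O)/C=C(\C)CCC=C(C)C | starting material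
2 | methyl (2E)-5-(5,5-dimethyl-1,2,4-trioxolan-3-yl)-3-methylpent-2-enoate (secondary ozonide) | COC(=O)/C=C(\C)CCC1OOC(C)(C)O1 | intermediate
3 | methyl (2E)-3-methyl-6-oxohex-2-enoate | COC(=O)/C=C(\C)CCC=O | intermediate
4 | S-ethyl 2-methylpropanethioate | CCSC(=O)C(C)C | starting material
5 | lithium 1-(ethylsulfanyl)-2-methylprop-1-en-1-olate | [Li+].CCSC([O-])=C(C)C | intermediate
6 | {[1-(ethylsulfanyl)-2-methylprop-1-en-1-yl]oxy}trimethylsilane | CCSC(O[Si](C)(C)C)=C(C)C | intermediate
7 | S-ethyl (3S,6E)-3-hydroxy-8-methoxy-2,2,6-trimethyl-8-oxooct-6-enethioate | CCSC(=O)C(C)(C)[C@@H](O)CC/C(C)=C/C(=O)OC | intermediate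
8 | S-ethyl (3S,6E)-3-[(tert-butyldimethylsilyl)oxy]-8-methoxy-2,2,6-trimethyl-8-oxooct-6-enethioate | CCSC(=O)C(C)(C)[C@@H](O[Si](C)(C)C(C)(C)C)CC/C(C)=C/C(=O)OC | intermediate
9 | methyl (2E,6S)-6-[(tert-butyldimethylsilyl)oxy]-3,7,7-trimethyl-8-oxooct-2-enoate | COC(=O)/C=C(\C)CC[C@H](O[Si](C)(C)C(C)(C)C)C(C)(C)C=O | intermediate
10 | 2-(2-bromoethyl)-2-methyl-1,3-dioxolane | CC1(CCBr)OCCO1 | starting material
11 | 5-{[2-(2-methyl-1,3-dioxolan-2-yl)ethyl]sulfanyl}-1-phenyl-1H-tetrazole | CC1(CCSc2nnnn2-c2ccccc2)OCCO1 | intermediate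
12 | 5-{[2-(2-methyl-1,3-dioxolan-2-yl)ethyl]sulfonyl}-1-phenyl-1H-tetrazole | CC1(CCS(=O)(=O)c2nnnn2-c2ccccc2)OCCO1 | intermediate
13 | potassium salt of the α-sulfonyl carbanion of 12 | [K+].CC1(C[CH-]S(=O)(=O)c2nnnn2-c2ccccc2)OCCO1 | intermediate
14 | methyl (2E,6S,8E)-6-[(tert-butyldimethylsilyl)oxy]-3,7,7-trimethyl-10-(2-methyl-1,3-dioxolan-2-yl)deca-2,8-dienoate | COC(=O)/C=C(\C)CC[C@H](O[Si](C)(C)C(C)(C)C)C(C)(C)/C=C/CC1(C)OCCO1 | intermediate
15 | methyl (2E,6S,8E)-6-[(tert-butyldimethylsilyl)oxy]-3,7,7-trimethyl-11-oxododeca-2,8-dienoate | COC(=O)/C=C(\C)CC[C@H](O[Si](C)(C)C(C)(C)C)C(C)(C)/C=C/CC(C)=O | intermediate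
16 | methyl (2E,6S,8E,10Z)-6-[(tert-butyldimethylsilyl)oxy]-3,7,7-trimethyl-11-[(triethylsilyl)oxy]dodeca-2,8,10-trienoate (precursor of the key step) | COC(=O)/C=C(\C)CC[C@H](O[Si](C)(C)C(C)(C)C)C(C)(C)/C=C/C=C(/C)O[Si](CC)(CC)CC | intermediate
17 | methyl 3β-[(tert-butyldimethylsilyl)oxy]-8α-[(triethylsilyl)oxy]drim-6-en-11-oate (product of the key step) | COC(=O)[C@@H]1[C@@]2(C)CC[C@H](O[Si](C)(C)C(C)(C)C)C(C)(C)[C@@H]2C=C[C@@]1(C)O[Si](CC)(CC)CC | intermediate
18 | methyl 3β-[(tert-butyldimethylsilyl)oxy]-8α-[(triethylsilyl)oxy]driman-11-oate | COC(=O)[C@@H]1[C@@]2(C)CC[C@H](O[Si](C)(C)C(C)(C)C)C(C)(C)[C@@H]2CC[C@@]1(C)O[Si](CC)(CC)CC | intermediate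
19 | 3β-[(tert-butyldimethylsilyl)oxy]-8α-[(triethylsilyl)oxy]driman-11-ol | OC[C@@H]1[C@@]2(C)CC[C@H](O[Si](C)(C)C(C)(C)C)C(C)(C)[C@@H]2CC[C@@]1(C)O[Si](CC)(CC)CC | intermediate
20 | 3β-[(tert-butyldimethylsilyl)oxy]-11-(phenylsulfanyl)-8α-[(triethylsilyl)oxy]drimane | c1ccccc1SC[C@@H]1[C@@]2(C)CC[C@H](O[Si](C)(C)C(C)(C)C)C(C)(C)[C@@H]2CC[C@@]1(C)O[Si](CC)(CC)CC | intermediate
21 | 3β-[(tert-butyldimethylsilyl)oxy]-11-(phenylsulfonyl)-8α-[(triethylsilyl)oxy]drimane | O=S(=O)(c1ccccc1)C[C@@H]1[C@@]2(C)CC[C@H](O[Si](C)(C)C(C)(C)C)C(C)(C)[C@@H]2CC[C@@]1(C)O[Si](CC)(CC)CC | intermediate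
22 | (2E,6E)-farnesyl bromide | CC(C)=CCC/C(C)=C/CC/C(C)=C/CBr | starting material
23 | 11-lithio derivative of sulfone 21 | [Li+].O=S(=O)(c1ccccc1)[CH-][C@@H]1[C@@]2(C)CC[C@H](O[Si](C)(C)C(C)(C)C)C(C)(C)[C@@H]2CC[C@@]1(C)O[Si](CC)(CC)CC | intermediate
24 | 3β-[(tert-butyldimethylsilyl)oxy]-11-[(2E,6E)-farnesyl]-11-(phenylsulfonyl)-8α-[(triethylsilyl)oxy]drimane (both C11 epimers) | CC(C)=CCC/C(C)=C/CC/C(C)=C/CC(S(=O)(=O)c1ccccc1)[C@@H]1[C@@]2(C)CC[C@H](O[Si](C)(C)C(C)(C)C)C(C)(C)[C@@H]2CC[C@@]1(C)O[Si](CC)(CC)CC | intermediate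
25 | 3β-[(tert-butyldimethylsilyl)oxy]-11-[(2E,6E)-farnesyl]-8α-[(triethylsilyl)oxy]drimane | CC(C)=CCC/C(C)=C/CC/C(C)=C/CC[C@@H]1[C@@]2(C)CC[C@H](O[Si](C)(C)C(C)(C)C)C(C)(C)[C@@H]2CC[C@@]1(C)O[Si](CC)(CC)CC | intermediate
26 | 11-[(2E,6E)-farnesyl]drimane-3β,8α-diol | CC(C)=CCC/C(C)=C/CC/C(C)=C/CC[C@@H]1[C@@]2(C)CC[C@H](O)C(C)(C)[C@@H]2CC[C@@]1(C)O | intermediate
27 | 8α-hydroxy-11-[(2E,6E)-farnesyl]driman-3-one, (4aS,5R,6R,8aR)-6-hydroxy-1,1,4a,6-tetramethyl-5-[(3E,7E)-4,8,12-trimethyltrideca-3,7,11-trien-1-yl]octahydronaphthalen-2(1H)-one | CC(C)=CCC/C(C)=C/CC/C(C)=C/CC[C@@H]1[C@@]2(C)CCC(=O)C(C)(C)[C@@H]2CC[C@@]1(C)O | target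

Total step count: 19. Longest linear sequence: 16 steps (steps 1, 3, 4, 5, 8–19, from methyl geranate).

Steps most likely to fail

1. Step 11. The cycloaddition has to join two fully substituted termini (C8 and C10) and may be slow enough that prolonged heating erodes the silyl dienol ether. The ester-endo and equatorial-OTBS preferences may also be too weak, so that cis-fused or facially wrong cycloadducts form; any such diastereomer has to be removed before step 19 erases C3. Fallback, setting out from 14 and returning at 19: the dienophile is changed to an enal so that a Lewis acid can drive the cycloaddition at low temperature. Reduction of 14 with i-Bu2AlH (CH2Cl2, −78 °C) would give the allylic alcohol (2E,6S,8E)-6-[(tert-butyldimethylsilyl)oxy]-3,7,7-trimethyl-10-(2-methyl-1,3-dioxolan-2-yl)deca-2,8-dien-1-ol F1. MnO2 (CH2Cl2, rt) would give the enal (2E,6S,8E)-6-[(tert-butyldimethylsilyl)oxy]-3,7,7-trimethyl-10-(2-methyl-1,3-dioxolan-2-yl)deca-2,8-dienal F2. PPTS in aqueous acetone would give the keto enal (2E,6S,8E)-6-[(tert-butyldimethylsilyl)oxy]-3,7,7-trimethyl-11-oxododeca-2,8-dienal F3. Et3SiOTf and Et3N (CH2Cl2, −78 °C) would give the silyl dienol ether (2E,6S,8E,10Z)-6-[(tert-butyldimethylsilyl)oxy]-3,7,7-trimethyl-11-[(triethylsilyl)oxy]dodeca-2,8,10-trienal F4. Me2AlCl (CH2Cl2, −78 °C) would then give the cycloadduct 3β-[(tert-butyldimethylsilyl)oxy]-8α-[(triethylsilyl)oxy]drim-6-en-11-al F5, by the established Lewis acid-catalysed intramolecular Diels–Alder reaction of undeca-2,8,10-trienals. NaBH4 (MeOH, 0 °C) would give 3β-[(tert-butyldimethylsilyl)oxy]-8α-[(triethylsilyl)oxy]drim-6-en-11-ol F6, and hydrogenation of this alcohol (H2, PtO2, EtOAc) would give 19.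

2. Step 9. Acid-promoted enolization may move the C5=C6 alkene into conjugation with the ketone, after which step 10 would silylate towards the wrong, cross-conjugated diene. Fallback, setting out from 9 and returning at 15: the ketone is carried as a silyl-protected secondary alcohol and unveiled by neutral oxidation. Butane-1,3-diol would be thioetherified at its primary hydroxyl (1-phenyl-1H-tetrazole-5-thiol, PPh3, DIAD, THF) to racemic 4-[(1-phenyl-1H-tetrazol-5-yl)sulfanyl]butan-2-ol F7. Oxidation (H2O2, (NH4)6Mo7O24·4H2O, EtOH) would give 4-[(1-phenyl-1H-tetrazol-5-yl)sulfonyl]butan-2-ol F8, and silylation (Et3SiCl, imidazole, CH2Cl2) would give 1-phenyl-5-({3-[(triethylsilyl)oxy]butyl}sulfonyl)-1H-tetrazole F9. Julia–Kocienski olefination of 9 with this sulfone (KN(SiMe3)2, DME, −78 °C) would give methyl (2E,6S,8E)-6-[(tert-butyldimethylsilyl)oxy]-3,7,7-trimethyl-11-[(triethylsilyl)oxy]dodeca-2,8-dienoate F10 as C11 epimers. PPTS in MeOH at 0 °C would remove only the triethylsilyl group to give methyl (2E,6S,8E)-6-[(tert-butyldimethylsilyl)oxy]-11-hydroxy-3,7,7-trimethyldodeca-2,8-dienoate F11. Dess–Martin oxidation (NaHCO3, CH2Cl2) would then give 15 without exposing the β,γ-enone to acid.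

3. Step 3. The promoter may show insufficient or inverted facial selectivity with the sulfur-substituted ketene acetal, which would carry through as loss of optical purity or as the enantiomeric series. Fallback, setting out from 3 and 6 and returning at 7: the stereocentre is set by reagent-controlled ketone reduction. BF3·OEt2 (CH2Cl2, −78 °C) would give the racemic aldol S-ethyl (6E)-3-hydroxy-8-methoxy-2,2,6-trimethyl-8-oxooct-6-enethioate F12. Dess–Martin oxidation would give the β-keto thioester S-ethyl (6E)-8-methoxy-2,2,6-trimethyl-3,8-dioxooct-6-enethioate F13. Corey–Bakshi–Shibata reduction with the (R)-2-methyl oxazaborolidine and catecholborane (toluene, −78 °C), in which the quaternary carbon acts as the large group, would give 7.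

Further compounds
F1 | step 11 | (2E,6S,8E)-6-[(tert-butyldimethylsilyl)oxy]-3,7,7-trimethyl-10-(2-methyl-1,3-dioxolan-2-yl)deca-2,8-dien-1-ol | OC/C=C(\C)CC[C@H](O[Si](C)(C)C(C)(C)C)C(C)(C)/C=C/CC1(C)OCCO1
F2 | step 11 | (2E,6S,8E)-6-[(tert-butyldimethylsilyl)oxy]-3,7,7-trimethyl-10-(2-methyl-1,3-dioxolan-2-yl)deca-2,8-dienal | O=C/C=C(\C)CC[C@H](O[Si](C)(C)C(C)(C)C)C(C)(C)/C=C/CC1(C)OCCO1
F3 | step 11 | (2E,6S,8E)-6-[(tert-butyldimethylsilyl)oxy]-3,7,7-trimethyl-11-oxododeca-2,8-dienal | O=C/C=C(\C)CC[C@H](O[Si](C)(C)C(C)(C)C)C(C)(C)/C=C/CC(C)=O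
F4 | step 11 | (2E,6S,8E,10Z)-6-[(tert-butyldimethylsilyl)oxy]-3,7,7-trimethyl-11-[(triethylsilyl)oxy]dodeca-2,8,10-trienal | O=C/C=C(\C)CC[C@H](O[Si](C)(C)C(C)(C)C)C(C)(C)/C=C/C=C(/C)O[Si](CC)(CC)CC
F5 | step 11 | 3β-[(tert-butyldimethylsilyl)oxy]-8α-[(triethylsilyl)oxy]drim-6-en-11-al | O=C[C@@H]1[C@@]2(C)CC[C@H](O[Si](C)(C)C(C)(C)C)C(C)(C)[C@@H]2C=C[C@@]1(C)O[Si](CC)(CC)CC
F6 | step 11 | 3β-[(tert-butyldimethylsilyl)oxy]-8α-[(triethylsilyl)oxy]drim-6-en-11-ol | OC[C@@H]1[C@@]2(C)CC[C@H](O[Si](C)(C)C(C)(C)C)C(C)(C)[C@@H]2C=C[C@@]1(C)O[Si](CC)(CC)CC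
F7 | step 9 | 4-[(1-phenyl-1H-tetrazol-5-yl)sulfanyl]butan-2-ol (racemic) | CC(O)CCSc1nnnn1-c1ccccc1
F8 | step 9 | 4-[(1-phenyl-1H-tetrazol-5-yl)sulfonyl]butan-2-ol (racemic) | CC(O)CCS(=O)(=O)c1nnnn1-c1ccccc1
F9 | step 9 | 1-phenyl-5-({3-[(triethylsilyl)oxy]butyl}sulfonyl)-1H-tetrazole (racemic) | CC(CCS(=O)(=O)c1nnnn1-c1ccccc1)O[Si](CC)(CC)CC
F10 | step 9 | methyl (2E,6S,8E)-6-[(tert-butyldimethylsilyl)oxy]-3,7,7-trimethyl-11-[(triethylsilyl)oxy]dodeca-2,8-dienoate (C11 epimers) | COC(=O)/C=C(\C)CC[C@H](O[Si](C)(C)C(C)(C)C)C(C)(C)/C=C/CC(C)O[Si](CC)(CC)CC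
F11 | step 9 | methyl (2E,6S,8E)-6-[(tert-butyldimethylsilyl)oxy]-11-hydroxy-3,7,7-trimethyldodeca-2,8-dienoate (C11 epimers) | COC(=O)/C=C(\C)CC[C@H](O[Si](C)(C)C(C)(C)C)C(C)(C)/C=C/CC(C)O
F12 | step 3 | S-ethyl (6E)-3-hydroxy-8-methoxy-2,2,6-trimethyl-8-oxooct-6-enethioate (racemic) | CCSC(=O)C(C)(C)C(O)CC/C(C)=C/C(=O)OC
F13 | step 3 | S-ethyl (6E)-8-methoxy-2,2,6-trimethyl-3,8-dioxooct-6-enethioate | CCSC(=O)C(C)(C)C(=O)CC/C(C)=C/C(=O)OC
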